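Each starting material that reacts leaves as one product and one by-product, so the fraction x of the charge standing as product and the fraction left as starting material add up to one.

    starting material + partner ⇌ product + by-product (K1 = 35, k1 = 23 M⁻¹ h⁻¹)
    partner → decomposed reagent (k2 = 0.21 h⁻¹)
    gas ⇌ partner, rate k3*(csat - [partner]) (k3 = 6.2 h⁻¹, csat = 3.0 mM)

| flask | starting material | gas | time |
|---|---|---|---|
| teal | 5.0 mM | 3.0 mM (held) | 20 h |
| ochre | 10 mM | 3.0 mM (held) | 20 h |
| grey | 20 mM | 3.0 mM (held) | 20 h |
| amber | 40 mM | 3.0 mM (held) | 20 h |

- at the start none of partner is dissolved
- "hardly changes" means that all values lie within two and a half points (for a concentration: within two and a half percent of the largest)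
- run time (teal): 20 h

- [product] at the end for teal, ochre, grey, amber, in this order
- how the row runs (falls all the way / rises, then falls / hardly changes / falls, then rises / rises all the way)

Dissolved partner starts from nothing and cannot climb past 3.0 mM, so the forward step is at most a pseudo-first-order decay of starting material, and the way back can only subtract from x. The quantity to carry is the lifetime count, the forward constant times the saturation level times the run time, 1.38. No charge stands in it, so one ceiling serves all four flasks: x stays below one minus exp(−n), which is 0.748.

For a floor, let the whole charge draw on partner throughout, which keeps partner no lower than 2.85 mM in teal and 2.54 mM in amber, once a lag equal to the inverse of partner's total loss constant has passed. Let the back step run with one of its two x factors held at the ceiling. Then x relaxes at first order and reaches 0.714 in teal and 0.589 in amber, the lower of the two. A larger charge lowers this floor, so ochre and grey lie above amber's. Each flask after teal holds twice the charge of the one before, and twice amber's floor, 1.18, exceeds the ceiling, so the row must rise at each step.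

The forecast gives 3.6 mM, 7.05 mM, 13.6 mM and 25.4 mM, rises all the way, on the ground that “With partner roughly constant, the step is pseudo-first-order forward and second-order reverse”. As fractions, teal's 0.720 and amber's 0.635 lie inside the brackets.

The flasks give 3.60 mM, 7.06 mM, 13.6 mM and 25.5 mM, rises all the way, in line with the forecast. In teal at 7.55 h, decomposition takes partner 3.0 times as fast as the forward step, with a half-life of 3.3 h, yet the transfer from the gas has a half-time of 0.112 h, which is shorter. Partner in teal is made 1.00 times as fast as it is used at that moment and stands at 2.89 mM at the end, and teal ends with 72.0 % of its charge as product, 2.9 percentage points under the ceiling set by the 1.38 lifetimes, while amber ends with 63.8 %, 11 points under it.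

The constants used here belong to no real substance; what happens was integrated by code.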